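**Strategy.** The route rests on a late hetero-Diels–Alder union of two phenanthrene halves and on building ring A of each half by one annulation (phenanthrene numbering). In the upper half the aromatic C4a=C10a bond of ring B, conjugated with a vinyl group (C4=C3), serves as a diene towards the C=C bond of dimethylketene. One operation closes C2–C3 and C1–C10a, installs the gem-dimethyl ketone and rearomatises ring B by hydrogen shift. The precursor is a simple 4-vinyl-1-naphthol silyl ether. The same annulation with methylketene gives the catechol half; its o-quinone adds across the 3-methoxy enone of the upper half to set the cis ketal/benzylic ether pair.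

Key step: step 6

Remark on the chemistry: phenanthrene locants are used for both halves (plain for the upper, ketone-bearing half; primed for the lower, catechol-derived half); the target is the cis-fused (S)-ketal carbon C3, (S)-C4 isomer (CIP, read from the SMILES); the enantiomer of the phosphoric acid that gives this isomer in step 18 is chosen by trial.

**Upper half**

Step 1
Reactants: 1 3-methoxy-4-methylbenzaldehyde; 2 (2-carboxyethyl)triphenylphosphonium bromide
Product: 3 (E)-4-(3-methoxy-4-methylphenyl)but-3-enoic acid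
Conditions: NaN(SiMe3)2 (2.2 equiv), THF, 0 °C → rt; aq. HCl work-up
Reagents that add atoms: none
Why: Wittig olefination with the carboxylate-bearing ylide should give the β,γ-unsaturated acid (mainly E; either geometry serves in step 2), and no stereocentre is formed.

Step 2
Reactants: 3 (E)-4-(3-methoxy-4-methylphenyl)but-3-enoic acid
Product: 5 6-methoxy-7-methylnaphthalen-1-ol, via naphthyl acetate 4 (not isolated)
Conditions: Ac2O, NaOAc, 140 °C; then K2CO3 (cat.), MeOH, rt
Reagents that add atoms: none
Why: Mixed-anhydride formation, elimination to the vinylketene, six-electron electrocyclisation onto the arene carbon para to the methoxy group and tautomerisation (the classical 4-arylbut-3-enoic acid benzannulation) should give the naphthyl acetate, which methanolysis converts into the naphthol.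

Step 3
Reactants: 5 6-methoxy-7-methylnaphthalen-1-ol
Product: 6 4-bromo-6-methoxy-7-methylnaphthalen-1-ol
Conditions: NBS, MeCN, −20 °C → 0 °C
Reagents that add atoms: N-bromosuccinimide O=C1CCC(=O)N1Br
Why: Electrophilic aromatic bromination, in which the free naphthol hydroxyl directs the halogen to the para carbon of its own ring in preference to the positions activated only by the methoxy group.

Step 4
Reactants: 6 4-bromo-6-methoxy-7-methylnaphthalen-1-ol
Product: 7 [(4-bromo-6-methoxy-7-methylnaphthalen-1-yl)oxy]triisopropylsilane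
Conditions: TIPSCl, imidazole, DMF, rt
Reagents that add atoms: chlorotriisopropylsilane CC(C)[Si](Cl)(C(C)C)C(C)C
Why: Silyl ether formation masks the phenol with a bulky, electron-donating group that should tolerate the Lewis acid of step 6 and be removed by fluoride at the end.

Step 5
Reactants: 7 [(4-bromo-6-methoxy-7-methylnaphthalen-1-yl)oxy]triisopropylsilane
Product: 8 [(4-ethenyl-6-methoxy-7-methylnaphthalen-1-yl)oxy]triisopropylsilane
Conditions: CH2=CHSnBu3, Pd(PPh3)4 (5 mol %), toluene, 100 °C
Reagents that add atoms: tributyl(vinyl)stannane C=C[Sn](CCCC)(CCCC)CCCC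
Why: Stille cross-coupling of the aryl bromide installs the vinyl group (future C4 and C3) under neutral conditions that spare the aryl silyl ether.

Step 6
Reactants: 8 [(4-ethenyl-6-methoxy-7-methylnaphthalen-1-yl)oxy]triisopropylsilane
Product: 11 6-methoxy-1,1,7-trimethyl-9-[(triisopropylsilyl)oxy]-3,4-dihydrophenanthren-2(1H)-one, via cyclobutanone 9 (not isolated), via 10a-H isonaphthalene adduct 10 (not isolated)
Conditions: i-PrCOCl, Et3N, CH2Cl2, 0 °C → rt (dimethylketene in the flask); then 8, EtAlCl2 (2.5 equiv), −78 °C → rt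
Reagents that add atoms: isobutyryl chloride CC(C)C(=O)Cl (source of dimethylketene CC(C)=C=O)
Why: Proposed new method: the EtAlCl2-activated ketene should be attacked at its carbonyl carbon by the terminal vinyl carbon C3 of 8 (C2–C3 bond), giving an aluminium enolate tethered to a benzylic cation that the para silyloxy group delocalises over C4, C10a and the C9 oxygen; collapse at C4 gives cyclobutanone 9 reversibly, whereas attack of the enolate carbon C1 on the ortho carbon C10a gives the six-membered ring as isonaphthalene 10, which rearomatises irreversibly by proton transfer from C10a to C4. The closest known reactions are the Lewis acid-promoted ketene–alkene [2+2] cycloaddition, the Lewis acid-triggered opening of donor-substituted cyclobutanones to 1,4-zwitterions that are captured in formal [4+2] fashion, and the dearomative Diels–Alder reaction of 1-vinylnaphthalenes followed by rearomatisation. Ring A is closed by a stepwise polar formal [4+2] cycloaddition (Friedel–Crafts-type attack of the enolate on the arene-delocalised cation) in which the aromatic C4a=C10a bond is half of the diene. No stereocentre is formed, because C1 carries two methyl groups and C3 and C4 are methylene carbons in 11. The step needs six-ring closure to win over four-ring closure and over proton loss to an open-chain enone: ring strain should let 9 re-ionise under the Lewis acid while rearomatisation makes the six-ring path a sink, the peri hydrogen at C5 turns the side chain towards C10a, and the quaternary C1 keeps 11 from enolising towards the arene or aromatising.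

Step 7
Reactants: 11 6-methoxy-1,1,7-trimethyl-9-[(triisopropylsilyl)oxy]-3,4-dihydrophenanthren-2(1H)-one
Product: 12 3-hydroxy-6-methoxy-1,1,7-trimethyl-9-[(triisopropylsilyl)oxy]phenanthren-2(1H)-one
Conditions: SeO2, 1,4-dioxane/H2O, 90 °C
Reagents that add atoms: selenium dioxide O=[Se]=O
Why: Riley oxidation should attack the only enolisable position (C3, since C1 is quaternary) to give the 2,3-diketone, which is expected to rest as the arene-conjugated diosphenol with the C3=C4 double bond.

Step 8
Reactants: 12 3-hydroxy-6-methoxy-1,1,7-trimethyl-9-[(triisopropylsilyl)oxy]phenanthren-2(1H)-one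
Product: 13 3,6-dimethoxy-1,1,7-trimethyl-9-[(triisopropylsilyl)oxy]phenanthren-2(1H)-one
Conditions: Me2SO4, K2CO3, acetone, 50 °C
Reagents that add atoms: dimethyl sulfate COS(=O)(=O)OC
Why: Williamson-type O-alkylation of the acidic diosphenol hydroxyl with a hard methylating agent should give the enol methyl ether rather than C4-methylation, under conditions that leave the aryl silyl ether intact.

**Lower half**

Step 9
Reactants: 14 3-hydroxy-4-methylbenzaldehyde
Product: 15 4-methyl-3-[(triisopropylsilyl)oxy]benzaldehyde
Conditions: TIPSCl, imidazole, DMF, rt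
Reagents that add atoms: chlorotriisopropylsilane CC(C)[Si](Cl)(C(C)C)C(C)C
Why: Silyl ether formation differentiates the future 6′-hydroxyl from the naphthol oxygen that is methylated in step 13.

Step 10
Reactants: 15 4-methyl-3-[(triisopropylsilyl)oxy]benzaldehyde; 2 (2-carboxyethyl)triphenylphosphonium bromide
Product: 16 (E)-4-{4-methyl-3-[(triisopropylsilyl)oxy]phenyl}but-3-enoic acid
Conditions: NaN(SiMe3)2 (2.2 equiv), THF, 0 °C → rt; aq. HCl work-up
Reagents that add atoms: none
Why: Wittig olefination as in step 1, with a non-nucleophilic amide base that should not cleave the aryl silyl ether.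

Step 11
Reactants: 16 (E)-4-{4-methyl-3-[(triisopropylsilyl)oxy]phenyl}but-3-enoic acid
Product: 18 7-methyl-6-[(triisopropylsilyl)oxy]naphthalen-1-ol, via naphthyl acetate 17 (not isolated)
Conditions: Ac2O, NaOAc, 140 °C; then N2H4·H2O, THF/MeOH, 0 °C
Reagents that add atoms: none
Why: The vinylketene electrocyclisation benzannulation of step 2 should close para to the bulky silyloxy group, and hydrazinolysis removes the aryl acetate selectively in the presence of the aryl silyl ether.

Step 12
Reactants: 18 7-methyl-6-[(triisopropylsilyl)oxy]naphthalen-1-ol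
Product: 19 4-bromo-7-methyl-6-[(triisopropylsilyl)oxy]naphthalen-1-ol
Conditions: NBS, MeCN, −20 °C → 0 °C
Reagents that add atoms: N-bromosuccinimide O=C1CCC(=O)N1Br
Why: Electrophilic aromatic bromination para to the free naphthol hydroxyl, as in step 3.

Step 13
Reactants: 19 4-bromo-7-methyl-6-[(triisopropylsilyl)oxy]naphthalen-1-ol
Product: 20 4-bromo-1-methoxy-7-methyl-6-[(triisopropylsilyl)oxy]naphthalene
Conditions: MeI, K2CO3, acetone, 40 °C
Reagents that add atoms: iodomethane CI
Why: Williamson ether synthesis installs the future 9′-methoxy group on the only free phenol.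

Step 14
Reactants: 20 4-bromo-1-methoxy-7-methyl-6-[(triisopropylsilyl)oxy]naphthalene
Product: 21 4-ethenyl-1-methoxy-7-methyl-6-[(triisopropylsilyl)oxy]naphthalene
Conditions: CH2=CHSnBu3, Pd(PPh3)4 (5 mol %), toluene, 100 °C
Reagents that add atoms: tributyl(vinyl)stannane C=C[Sn](CCCC)(CCCC)CCCC
Why: Stille cross-coupling, as in step 5.

Step 15
Reactants: 21 4-ethenyl-1-methoxy-7-methyl-6-[(triisopropylsilyl)oxy]naphthalene
Product: 24 9-methoxy-1,7-dimethyl-6-[(triisopropylsilyl)oxy]-3,4-dihydrophenanthren-2(1H)-one, via cyclobutanone 22 (not isolated), via 10a-H isonaphthalene adduct 23 (not isolated)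
Conditions: EtCOCl, Et3N, CH2Cl2, 0 °C → rt (methylketene in the flask); then 21, EtAlCl2 (2.5 equiv), −78 °C → rt
Reagents that add atoms: propionyl chloride CCC(=O)Cl (source of methylketene CC=C=O)
Why: Proposed new method: the same dearomative formal [4+2] annulation as in step 6 (vinyl carbon attacks the Lewis acid-bound ketene, the enolate closes on the ortho carbon of the para-methoxy-stabilised benzylic cation, then rearomatisation by proton shift), with the Lewis acid-promoted ketene–alkene [2+2] cycloaddition and the zwitterionic opening of donor-substituted cyclobutanones as closest known types; the C1 stereocentre is formed without control and is erased in step 16.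

Step 16
Reactants: 24 9-methoxy-1,7-dimethyl-6-[(triisopropylsilyl)oxy]-3,4-dihydrophenanthren-2(1H)-one
Product: 25 9-methoxy-1,7-dimethyl-6-[(triisopropylsilyl)oxy]phenanthren-2-ol
Conditions: DDQ (1.05 equiv), 1,4-dioxane, rt
Reagents that add atoms: none
Why: Quinone dehydrogenation (hydride abstraction from the enol of the 2-tetralone, then tautomerisation) should aromatise ring A to the 1-methyl-2-phenanthrol.

Step 17
Reactants: 25 9-methoxy-1,7-dimethyl-6-[(triisopropylsilyl)oxy]phenanthren-2-ol
Product: 26 9-methoxy-1,7-dimethyl-6-[(triisopropylsilyl)oxy]phenanthrene-2,3-dione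
Conditions: IBX, DMF, rt; used at once
Reagents that add atoms: 2-iodoxybenzoic acid O=C1OI(=O)(O)c2ccccc12
Why: Ortho-oxygenation of a phenol by IBX should deliver oxygen to the only free ortho carbon (C3′, since C1′ carries the methyl group) and oxidise the catechol-level intermediate on to the o-quinone.

**Union and deprotection**

Step 18
Reactants: 13 3,6-dimethoxy-1,1,7-trimethyl-9-[(triisopropylsilyl)oxy]phenanthren-2(1H)-one; 26 9-methoxy-1,7-dimethyl-6-[(triisopropylsilyl)oxy]phenanthrene-2,3-dione
Product: 27 bis(triisopropylsilyl) ether of actephilol C (cis-fused dioxane, S at the ketal carbon, S at C4)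
Conditions: TRIP (10 mol %, enantiomer as required for 27), 4 Å molecular sieves, toluene, −40 °C → −20 °C
Reagents that add atoms: none
Why: Proposed new method: an inverse-electron-demand oxa-Diels–Alder reaction in which the O=C–C=O unit of 26 adds suprafacially across the C3=C4 enol ether of 13, so that both C–O bonds form on one face and the ketal carbon and the benzylic CH come out cis; the chiral phosphoric acid 3,3′-bis(2,4,6-triisopropylphenyl)-1,1′-binaphthyl-2,2′-diyl hydrogen phosphate, hydrogen-bonded to the more basic C2′ carbonyl, is meant to select one enantiotopic face of planar 13; the regiochemistry is expected from bonding of the nucleophilic enol-ether carbon C4 to the oxygen of the more electrophilic C3′ carbonyl, with the oxygen of the 9′-methoxy-conjugated C2′ carbonyl closing on the oxocarbenium carbon C3; closest known types are the thermal o-quinone/enol ether hetero-Diels–Alder reaction to 1,4-benzodioxanes and phosphoric acid-catalysed oxa-Diels–Alder reactions of o-quinone methides.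

Step 19
Reactants: 27 bis(triisopropylsilyl) ether of actephilol C
Product: 28 actephilol C
Conditions: HF·pyridine, THF/pyridine, 0 °C → rt
Reagents that add atoms: none
Why: Fluoride-mediated cleavage of both aryl silyl ethers under buffered, non-basic conditions should avoid a free 9-phenoxide and with it retro-oxa-Michael opening at C4, so that both stereocentres are kept.

**Compound list**

1 | 3-methoxy-4-methylbenzaldehyde | COc1cc(C=O)ccc1C | starting material
2 | (2-carboxyethyl)triphenylphosphonium bromide | OC(=O)CC[P+](c1ccccc1)(c1ccccc1)c1ccccc1.[Br-] | starting material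
3 | (E)-4-(3-methoxy-4-methylphenyl)but-3-enoic acid | COc1cc(/C=C/CC(=O)O)ccc1C | intermediate
4 | 6-methoxy-7-methylnaphthalen-1-yl acetate | CC(=O)Oc1cccc2cc(OC)c(C)cc12 | intermediate
5 | 6-methoxy-7-methylnaphthalen-1-ol | Oc1cccc2cc(OC)c(C)cc12 | intermediate
6 | 4-bromo-6-methoxy-7-methylnaphthalen-1-ol | Oc1ccc(Br)c2cc(OC)c(C)cc12 | intermediate
7 | [(4-bromo-6-methoxy-7-methylnaphthalen-1-yl)oxy]triisopropylsilane | COc1cc2c(Br)ccc(O[Si](C(C)C)(C(C)C)C(C)C)c2cc1C | intermediate
8 | [(4-ethenyl-6-methoxy-7-methylnaphthalen-1-yl)oxy]triisopropylsilane | C=Cc1ccc(O[Si](C(C)C)(C(C)C)C(C)C)c2cc(C)c(OC)cc12 | intermediate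
9 | 3-{7-methoxy-6-methyl-4-[(triisopropylsilyl)oxy]naphthalen-1-yl}-2,2-dimethylcyclobutan-1-one (racemic) | CC1(C)C(=O)CC1c1ccc(O[Si](C(C)C)(C(C)C)C(C)C)c2cc(C)c(OC)cc12 | intermediate
10 | 6-methoxy-1,1,7-trimethyl-9-[(triisopropylsilyl)oxy]-3,10a-dihydrophenanthren-2(1H)-one (racemic) | CC1(C)C(=O)CC=C2c3cc(OC)c(C)cc3C(O[Si](C(C)C)(C(C)C)C(C)C)=CC12 | intermediate
11 | 6-methoxy-1,1,7-trimethyl-9-[(triisopropylsilyl)oxy]-3,4-dihydrophenanthren-2(1H)-one | CC1(C)C(=O)CCc2c1cc(O[Si](C(C)C)(C(C)C)C(C)C)c1cc(C)c(OC)cc21 | intermediate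
12 | 3-hydroxy-6-methoxy-1,1,7-trimethyl-9-[(triisopropylsilyl)oxy]phenanthren-2(1H)-one | CC1(C)C(=O)C(O)=Cc2c1cc(O[Si](C(C)C)(C(C)C)C(C)C)c1cc(C)c(OC)cc21 | intermediate
13 | 3,6-dimethoxy-1,1,7-trimethyl-9-[(triisopropylsilyl)oxy]phenanthren-2(1H)-one | COC1=Cc2c(cc(O[Si](C(C)C)(C(C)C)C(C)C)c3cc(C)c(OC)cc23)C(C)(C)C1=O | intermediate
14 | 3-hydroxy-4-methylbenzaldehyde | Cc1ccc(C=O)cc1O | starting material
15 | 4-methyl-3-[(triisopropylsilyl)oxy]benzaldehyde | Cc1ccc(C=O)cc1O[Si](C(C)C)(C(C)C)C(C)C | intermediate
16 | (E)-4-{4-methyl-3-[(triisopropylsilyl)oxy]phenyl}but-3-enoic acid | Cc1ccc(/C=C/CC(=O)O)cc1O[Si](C(C)C)(C(C)C)C(C)C | intermediate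
17 | 7-methyl-6-[(triisopropylsilyl)oxy]naphthalen-1-yl acetate | CC(=O)Oc1cccc2cc(O[Si](C(C)C)(C(C)C)C(C)C)c(C)cc12 | intermediate
18 | 7-methyl-6-[(triisopropylsilyl)oxy]naphthalen-1-ol | Oc1cccc2cc(O[Si](C(C)C)(C(C)C)C(C)C)c(C)cc12 | intermediate
19 | 4-bromo-7-methyl-6-[(triisopropylsilyl)oxy]naphthalen-1-ol | Oc1ccc(Br)c2cc(O[Si](C(C)C)(C(C)C)C(C)C)c(C)cc12 | intermediate
20 | 4-bromo-1-methoxy-7-methyl-6-[(triisopropylsilyl)oxy]naphthalene | COc1ccc(Br)c2cc(O[Si](C(C)C)(C(C)C)C(C)C)c(C)cc12 | intermediate
21 | 4-ethenyl-1-methoxy-7-methyl-6-[(triisopropylsilyl)oxy]naphthalene | C=Cc1ccc(OC)c2cc(C)c(O[Si](C(C)C)(C(C)C)C(C)C)cc12 | intermediate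
22 | 3-{4-methoxy-6-methyl-7-[(triisopropylsilyl)oxy]naphthalen-1-yl}-2-methylcyclobutan-1-one (stereoisomer mixture) | CC1C(=O)CC1c1ccc(OC)c2cc(C)c(O[Si](C(C)C)(C(C)C)C(C)C)cc12 | intermediate
23 | 9-methoxy-1,7-dimethyl-6-[(triisopropylsilyl)oxy]-3,10a-dihydrophenanthren-2(1H)-one (stereoisomer mixture) | CC1C(=O)CC=C2c3cc(O[Si](C(C)C)(C(C)C)C(C)C)c(C)cc3C(OC)=CC12 | intermediate
24 | 9-methoxy-1,7-dimethyl-6-[(triisopropylsilyl)oxy]-3,4-dihydrophenanthren-2(1H)-one (racemic) | CC1C(=O)CCc2c1cc(OC)c1cc(C)c(O[Si](C(C)C)(C(C)C)C(C)C)cc21 | intermediate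
25 | 9-methoxy-1,7-dimethyl-6-[(triisopropylsilyl)oxy]phenanthren-2-ol | Cc1c(O)ccc2c1cc(OC)c1cc(C)c(O[Si](C(C)C)(C(C)C)C(C)C)cc21 | intermediate
26 | 9-methoxy-1,7-dimethyl-6-[(triisopropylsilyl)oxy]phenanthrene-2,3-dione | CC1=C2C=C(OC)c3cc(C)c(O[Si](C(C)C)(C(C)C)C(C)C)cc3C2=CC(=O)C1=O | intermediate
27 | bis(triisopropylsilyl) ether of actephilol C: upper 3,6-dimethoxy-1,1,7-trimethyl-9-silyloxy-3,4-dihydrophenanthren-2(1H)-one joined C3–O2′ and C4–O3′ to the lower 9′-methoxy-1′,7′-dimethyl-6′-silyloxyphenanthrene-2′,3′-diyl dioxy unit; cis-fused, (S) ketal carbon, (S) C4 | COc1cc2c3c(cc(O[Si](C(C)C)(C(C)C)C(C)C)c2cc1C)C(C)(C)C(=O)[C@@]1(OC)Oc2c(cc4c(cc(OC)c5cc(C)c(O[Si](C(C)C)(C(C)C)C(C)C)cc54)c2C)O[C@@H]31 | intermediate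
28 | actephilol C (as 27 with free 9-OH and 6′-OH) | COc1cc2c3c(cc(O)c2cc1C)C(C)(C)C(=O)[C@@]1(OC)Oc2c(cc4c(cc(OC)c5cc(C)c(O)cc54)c2C)O[C@@H]31 | target

**Step count and risks**

Total step count: 19 (steps 1–8 upper half, steps 9–17 lower half, steps 18–19 union and deprotection).
Longest linear sequence: 11 steps (14 → 28, steps 9–19).

Steps most likely to fail:

1. Step 6. The zwitterion may collapse only at the benzylic carbon and stay as the cyclobutanone, lose a proton to an open-chain aryl enone, or the electron-rich vinylarene may oligomerise cationically under the Lewis acid, so that closure at C10a does not occur. Fallback, setting out from 7 and coming back at 11: Negishi coupling of 7 with (4-methylpent-3-en-1-yl)zinc bromide (Pd(PPh3)4, THF, 60 °C) would give the homoprenyl arene F1. Epoxidation with mCPBA (NaHCO3, CH2Cl2, 0 °C) would give the trisubstituted epoxide F2. BF3·OEt2 (CH2Cl2, −78 °C) should open the epoxide at its tertiary carbon and close ring A by Friedel–Crafts attack of C10a (epoxide-initiated cation–arene cyclisation), giving the secondary alcohol F3. Dess–Martin oxidation of F3 returns to ketone 11.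

2. Step 15. The same competing four-ring collapse, proton loss and oligomerisation apply, together with fast self-dimerisation of the monosubstituted ketene before it meets the alkene. Fallback, setting out from 20 and coming back at 25 (steps 15 and 16 are bypassed): Negishi coupling of 20 with pent-3-yn-1-ylzinc bromide (Pd(PPh3)4, THF, 60 °C) would give the internal alkyne F4. PdCl2-catalysed oxidation in DMSO (140 °C) would give the 1,2-diketone F5. BF3·OEt2 (CH2Cl2, 0 °C → rt) should close ring A by intramolecular Friedel–Crafts hydroxyalkylation of C10a at the methyl ketone carbon, and loss of water with enolisation gives phenanthrol 25.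

3. Step 18. Facial discrimination by the chiral acid may be poor, an uncatalysed background addition may erode it, and the o-quinone may decay (tautomerisation through its C1′ methyl group) before it is trapped. Fallback, setting out from 13 and 26 and coming back at 27: the uncatalysed thermal hetero-Diels–Alder addition (toluene, rt → 40 °C, freshly prepared 26 in slight excess) should give the racemic cis adduct, that is 27 together with its enantiomer F6. Preparative HPLC on a chiral stationary phase (amylose tris(3,5-dimethylphenylcarbamate)) then separates 27 from F6.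

Further compounds
F1 | step 6 | [(6-methoxy-7-methyl-4-(4-methylpent-3-en-1-yl)naphthalen-1-yl)oxy]triisopropylsilane | CC(C)=CCCc1ccc(O[Si](C(C)C)(C(C)C)C(C)C)c2cc(C)c(OC)cc12
F2 | step 6 | {[4-(2-(3,3-dimethyloxiran-2-yl)ethyl)-6-methoxy-7-methylnaphthalen-1-yl]oxy}triisopropylsilane (racemic) | CC1(C)OC1CCc1ccc(O[Si](C(C)C)(C(C)C)C(C)C)c2cc(C)c(OC)cc12
F3 | step 6 | 6-methoxy-1,1,7-trimethyl-9-[(triisopropylsilyl)oxy]-1,2,3,4-tetrahydrophenanthren-2-ol (racemic) | CC1(C)C(O)CCc2c1cc(O[Si](C(C)C)(C(C)C)C(C)C)c1cc(C)c(OC)cc21
F4 | step 15 | 1-methoxy-7-methyl-4-(pent-3-yn-1-yl)-6-[(triisopropylsilyl)oxy]naphthalene | CC#CCCc1ccc(OC)c2cc(C)c(O[Si](C(C)C)(C(C)C)C(C)C)cc12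
F5 | step 15 | 5-{4-methoxy-6-methyl-7-[(triisopropylsilyl)oxy]naphthalen-1-yl}pentane-2,3-dione | CC(=O)C(=O)CCc1ccc(OC)c2cc(C)c(O[Si](C(C)C)(C(C)C)C(C)C)cc12
F6 | step 18 | enantiomer of 27 (cis-fused, R at the ketal carbon, R at C4) | COc1cc2c3c(cc(O[Si](C(C)C)(C(C)C)C(C)C)c2cc1C)C(C)(C)C(=O)[C@]1(OC)Oc2c(cc4c(cc(OC)c5cc(C)c(O[Si](C(C)C)(C(C)C)C(C)C)cc54)c2C)O[C@H]31
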